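**Retrosynthetic overview**

1. Atoms carry the locants of the target SMILES (C1–C26, O18). Ring B (C2, C3, C4, C5, C6, C7, C9, C22) without C3 is a cyclohept-4-enone: C2=O lies between C22 and C4, with C6=C7 across the ring. That is the retron of an oxyallyl–diene (4+3) cycloaddition, and C3 is a methylene beside that carbonyl; the plan rests on this.
2. Target ⇒ (desilylation; C1 methyl through the C2 enol triflate) eight-membered C2 ketone ⇒ one-carbon ring expansion with Me3SiCHN2/AlMe3, which inserts C3 between C2 and C4 of the 5-7-6-5 ketone.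
3. 5-7-6-5 ketone ⇒ intramolecular (4+3) of the oxyallyl cation C22–C2(O)–C4 (chloromethyl ketone on the C19 arm) with the diene C5=C6–C7=C9 (on the C11 arm); ring C and the seven-membered ring close together (bonds C22–C9 and C4–C5).
4. Cycloaddition substrate ⇒ Negishi coupling (C10–C9) of a ring D alkyl iodide with a ring A dienyl iodide. Ring D comes from 2-methylcyclopent-2-en-1-one (asymmetric conjugate addition/allylation for C11 and C19, then C12 and C17 by substrate control); ring A comes from 3-methylcyclopent-2-en-1-one (C25 by asymmetric conjugate reduction).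
5. Order of rings: D and A from the two cyclopentenones, then C plus the seven-membered ring in one step, then ring B by expansion.

Key step: step 17

Remark: the chiral copper ligands of steps 1 and 11 are taken as the enantiomers that lead to the 3S centres drawn; the sense of induction is to be confirmed on the first intermediate of each branch.

**Route**

Step 1
Reactants: 1 2-methylcyclopent-2-en-1-one
Product: 3 (2R,3S)-3-{[dimethyl(phenyl)silyl]methyl}-2-methyl-2-(prop-2-en-1-yl)cyclopentan-1-one, via magnesium enolate 2 (not isolated)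
Conditions: PhMe2SiCH2MgCl, Cu(OTf)2 (cat.), chiral imidazolinium salt (NHC precursor, cat.), Et2O, −30 °C; then allyl iodide, DMPU, THF, −30 °C → rt
Reagents that add atoms: [(dimethylphenylsilyl)methyl]magnesium chloride, C[Si](C)(C[Mg]Cl)c1ccccc1; allyl iodide, C=CCI
Why: Copper-catalysed asymmetric conjugate addition of an organomagnesium reagent to an α-substituted cyclopentenone under a chiral carbene ligand is expected to set C11 (3S), and C-allylation of enolate 2 anti to the new β-substituent then fixes the quaternary C19 (2R) with its methyl cis to the silylmethyl arm, a tandem conjugate addition–enolate alkylation.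

Step 2
Reactants: 3 (2R,3S)-3-{[dimethyl(phenyl)silyl]methyl}-2-methyl-2-(prop-2-en-1-yl)cyclopentan-1-one
Product: 5 (4S,5R)-4-{[dimethyl(phenyl)silyl]methyl}-5-methyl-5-(prop-2-en-1-yl)cyclopent-2-en-1-one, via trimethylsilyl enol ether 4 (not isolated)
Conditions: LDA, Me3SiCl, THF, −78 °C; then Pd(OAc)2, MeCN, rt
Reagents that add atoms: none
Why: Saegusa–Ito oxidation, in which C16 is the only enolisable position because C19 is quaternary, so one silyl enol ether forms and Pd(OAc)2 dehydrosilylates it to the C16=C12 enone without touching C11 or C19.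

Step 3
Reactants: 5 (4S,5R)-4-{[dimethyl(phenyl)silyl]methyl}-5-methyl-5-(prop-2-en-1-yl)cyclopent-2-en-1-one
Product: 7 (2R,3S,4S)-3-{[dimethyl(phenyl)silyl]methyl}-2-methyl-4-(propan-2-yl)-2-(prop-2-en-1-yl)cyclopentan-1-one, via trimethylsilyl enol ether 6 (not isolated)
Conditions: i-PrMgCl, CuBr·SMe2 (cat.), Me3SiCl, THF, −78 °C; then 1 M HCl, rt
Reagents that add atoms: isopropylmagnesium chloride, CC(C)[Mg]Cl
Why: Copper-catalysed 1,4-addition accelerated by Me3SiCl should deliver the isopropyl group to C12 anti to the adjacent C11 silylmethyl arm, the trans relationship typical of cuprate additions to 4-substituted cyclopentenones, and enol ether 6 is hydrolysed on acidic work-up.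

Step 4
Reactants: 7 (2R,3S,4S)-3-{[dimethyl(phenyl)silyl]methyl}-2-methyl-4-(propan-2-yl)-2-(prop-2-en-1-yl)cyclopentan-1-one
Product: 8 (1R,2R,3S,4S)-3-{[dimethyl(phenyl)silyl]methyl}-2-methyl-4-(propan-2-yl)-2-(prop-2-en-1-yl)cyclopentan-1-ol
Conditions: NaBH4, MeOH, −20 °C
Reagents that add atoms: none
Why: Borohydride reduction in which the three large ring substituents sit pseudo-equatorial and leave the C19 methyl pseudo-axial, so hydride should attack C17 from the face opposite that methyl, as in 17-oxo steroids, giving the 17R alcohol cis to the methyl.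

Step 5
Reactants: 8 (1R,2R,3S,4S)-3-{[dimethyl(phenyl)silyl]methyl}-2-methyl-4-(propan-2-yl)-2-(prop-2-en-1-yl)cyclopentan-1-ol
Product: 9 tert-butyldimethylsilyl ether of 8
Conditions: TBSOTf, 2,6-lutidine, CH2Cl2, 0 °C
Reagents that add atoms: tert-butyldimethylsilyl trifluoromethanesulfonate, CC(C)(C)[Si](C)(C)OS(=O)(=O)C(F)(F)F
Why: O-Silylation of the hindered secondary alcohol with the silyl triflate protects O18 for the oxidations and organometallic steps that follow, with no change at any stereocentre.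

Step 6
Reactants: 9 tert-butyldimethylsilyl ether of 8
Product: 11 3-[(1R,2S,3S,5R)-5-{[tert-butyl(dimethyl)silyl]oxy}-2-{[dimethyl(phenyl)silyl]methyl}-1-methyl-3-(propan-2-yl)cyclopentyl]propan-1-ol, via B-alkyl-9-BBN adduct 10 (not isolated)
Conditions: 9-BBN, THF, 0 °C → rt; then NaOH, H2O2, H2O, 0 °C
Reagents that add atoms: hydrogen peroxide, OO
Why: Hydroboration–oxidation, in which 9-BBN adds to the terminal alkene with anti-Markovnikov selectivity and alkaline peroxide oxidises the C–B bond to the primary alcohol at C2, leaving both silyl groups intact.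

Step 7
Reactants: 11 3-[(1R,2S,3S,5R)-5-{[tert-butyl(dimethyl)silyl]oxy}-2-{[dimethyl(phenyl)silyl]methyl}-1-methyl-3-(propan-2-yl)cyclopentyl]propan-1-ol
Product: 12 3-[(1R,2S,3S,5R)-5-{[tert-butyl(dimethyl)silyl]oxy}-2-{[dimethyl(phenyl)silyl]methyl}-1-methyl-3-(propan-2-yl)cyclopentyl]propanoic acid
Conditions: TEMPO (cat.), PhI(OAc)2, MeCN/H2O, rt
Reagents that add atoms: water, O
Why: Nitroxyl-catalysed oxidation with PhI(OAc)2 in aqueous acetonitrile takes the primary alcohol through the aldehyde hydrate to the carboxylic acid, and the silyl ether and the aryl silane are inert to it.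

Step 8
Reactants: 12 3-[(1R,2S,3S,5R)-5-{[tert-butyl(dimethyl)silyl]oxy}-2-{[dimethyl(phenyl)silyl]methyl}-1-methyl-3-(propan-2-yl)cyclopentyl]propanoic acid
Product: 13 N-methoxy-N-methylamide of 12
Conditions: MeNH(OMe)·HCl, EDC·HCl, DMAP (cat.), i-Pr2NEt, CH2Cl2, rt
Reagents that add atoms: N,O-dimethylhydroxylamine hydrochloride, CNOC.Cl
Why: Carbodiimide-mediated amide coupling gives the N-methoxy-N-methylamide, which later accepts exactly one equivalent of a carbon nucleophile.

Step 9
Reactants: 13 N-methoxy-N-methylamide of 12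
Product: 14 3-[(1R,2S,3S,5R)-5-{[tert-butyl(dimethyl)silyl]oxy}-2-(hydroxymethyl)-1-methyl-3-(propan-2-yl)cyclopentyl]-N-methoxy-N-methylpropanamide
Conditions: KBr, AcOOH, NaOAc, AcOH, rt
Reagents that add atoms: peracetic acid, CC(=O)OO
Why: Fleming–Tamao oxidation, in which bromodesilylation of the phenyl group and a peracid-induced 1,2-shift from silicon to oxygen convert C10–Si into C10–OH with retention and without touching the ring stereocentres.

Step 10
Reactants: 14 3-[(1R,2S,3S,5R)-5-{[tert-butyl(dimethyl)silyl]oxy}-2-(hydroxymethyl)-1-methyl-3-(propan-2-yl)cyclopentyl]-N-methoxy-N-methylpropanamide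
Product: 15 3-[(1R,2S,3S,5R)-5-{[tert-butyl(dimethyl)silyl]oxy}-2-(iodomethyl)-1-methyl-3-(propan-2-yl)cyclopentyl]-N-methoxy-N-methylpropanamide
Conditions: I2, PPh3, imidazole, CH2Cl2, 0 °C → rt
Reagents that add atoms: iodine, II
Why: Appel-type iodination, in which the primary alcohol is activated as its oxyphosphonium ion and displaced by iodide in an SN2 reaction at C10, which is not a stereocentre.

Step 11
Reactants: 16 3-methylcyclopent-2-en-1-one
Product: 19 (3S)-3-methylcyclopent-1-en-1-yl trifluoromethanesulfonate, via bis(enoxy)diphenylsilane 17 (not isolated), via lithium enolate 18 (not isolated)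
Conditions: CuCl (cat.), NaOt-Bu (cat.), p-tol-BINAP (cat., enantiomer giving 3S), Ph2SiH2, toluene, 0 °C; then MeLi, THF, 0 °C; then PhNTf2, −78 °C → rt
Reagents that add atoms: N-phenylbis(trifluoromethanesulfonimide), O=S(=O)(N(c1ccccc1)S(=O)(=O)C(F)(F)F)C(F)(F)F
Why: Copper hydride-catalysed asymmetric conjugate reduction with a chiral bisphosphine sets C25 (3S) by face-selective hydride delivery to the β-carbon and gives the enol derivative regiospecifically between C6 and C5, and cleavage of the Si–O bonds by MeLi followed by O-triflation of the lithium enolate keeps that regiochemistry.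

Step 12
Reactants: 19 (3S)-3-methylcyclopent-1-en-1-yl trifluoromethanesulfonate
Product: 20 (3S)-1-ethynyl-3-methylcyclopent-1-ene
Conditions: HC≡CMgBr, ZnBr2, THF, 0 °C; then 19, Pd(PPh3)4 (cat.), rt
Reagents that add atoms: ethynylmagnesium bromide, C#C[Mg]Br
Why: Negishi-type alkynylation, in which zerovalent palladium inserts into the enol triflate, ethynylzinc bromide transmetalates and reductive elimination gives the enyne without touching C25, the volatile product being carried on as a solution.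

Step 13
Reactants: 20 (3S)-1-ethynyl-3-methylcyclopent-1-ene
Product: 22 (3S)-1-[(1E)-1-iodoprop-1-en-2-yl]-3-methylcyclopent-1-ene, via alkenylalane 21 (not isolated)
Conditions: AlMe3, Cp2ZrCl2 (cat.), CH2Cl2, 0 °C → rt; then I2, THF, −30 → 0 °C
Reagents that add atoms: trimethylaluminium, C[Al](C)C; iodine, II
Why: Zirconium-catalysed carboalumination (Negishi) adds methyl and aluminium syn across the terminal alkyne with methyl on the internal carbon C7, and iodinolysis of the C–Al bond with retention gives the E iodide at C9.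

Step 14
Reactants: 15 ring D iodide (C10–I); 22 (3S)-1-[(1E)-1-iodoprop-1-en-2-yl]-3-methylcyclopent-1-ene
Product: 24 3-[(1R,2S,3S,5R)-5-{[tert-butyl(dimethyl)silyl]oxy}-1-methyl-2-{(2E)-3-[(3S)-3-methylcyclopent-1-en-1-yl]but-2-en-1-yl}-3-(propan-2-yl)cyclopentyl]-N-methoxy-N-methylpropanamide, via alkylzinc iodide 23 (not isolated)
Conditions: Zn, LiCl, THF, 50 °C; then 22, PdCl2(dppf) (cat.), THF, 50 °C
Reagents that add atoms: none
Why: Negishi coupling, in which zinc inserts into the primary C10–I bond without affecting the amide or the silyl ether and palladium-catalysed sp3–sp2 coupling with the alkenyl iodide forms C10–C9 with retention of the E geometry of C7=C9.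

Step 15
Reactants: 24 diene N-methoxy-N-methylamide
Product: 25 1-chloro-4-[(1R,2S,3S,5R)-5-{[tert-butyl(dimethyl)silyl]oxy}-1-methyl-2-{(2E)-3-[(3S)-3-methylcyclopent-1-en-1-yl]but-2-en-1-yl}-3-(propan-2-yl)cyclopentyl]butan-2-one
Conditions: ICH2Cl, MeLi·LiBr, THF, −78 °C; then NH4Cl (aq)
Reagents that add atoms: chloroiodomethane, ClCI
Why: Acylation of chloromethyllithium, generated in the presence of the amide by iodine–lithium exchange, in which the chelated tetrahedral adduct prevents over-addition and collapses to the chloromethyl ketone on quench, so that no electrophilic halogen source ever meets the diene.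

Step 16
Reactants: 25 chloromethyl ketone
Product: 27 (5S,9S,11S,12S,17R,19R,22S,25S) 5-7-6-5 tetracyclic C2 ketone tert-butyldimethylsilyl ether, via oxyallyl cation 26 (not isolated)
Conditions: Et3N, (CF3)2CHOH, 0 °C → rt; then DBU, CH2Cl2, rt
Reagents that add atoms: none
Why: Intramolecular oxyallyl–diene (4+3) cycloaddition, in which base-induced loss of chloride from the C22 enolate in the ionising fluoro alcohol gives cation 26, which should add across C9 and C5 of the s-cis diene through a chair-like tether with the diene equatorial (C9 S and, by suprafacial addition to the E diene, C5 S, which means bonding on the diene face syn to the C25 methyl, so the tether has to outweigh that small local bias), while C22, being α to the new ketone, is converged by DBU to the trans ring fusion that avoids a 1,3-diaxial clash between C2 and the C19 methyl.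

Step 17
Reactants: 27 5-7-6-5 tetracyclic C2 ketone tert-butyldimethylsilyl ether; 28 (trimethylsilyl)diazomethane
Product: 30 (5S,9S,11S,12S,17R,19R,22S,25S) 5-8-6-5 tetracyclic C2 ketone tert-butyldimethylsilyl ether, via α-silyl ketone 29 (not isolated)
Conditions: Me3SiCHN2, AlMe3, CH2Cl2, −78 → −20 °C; then K2CO3, MeOH, rt
Reagents that add atoms: (trimethylsilyl)diazomethane (28), C[Si](C)(C)C=[N+]=[N-]
Why: AlMe3 activates the C2 carbonyl, the diazo carbon of 28 adds to C2 to give a diazonium aluminate betaine, and a 1,2-shift of C4 from C2 to the new carbon with loss of N2 gives α-silyl ketone 29, which K2CO3 in methanol protodesilylates to 30. The closest known reaction type is the Lewis acid-promoted homologation of cycloalkanones with trimethylsilyldiazomethane, a Tiffeneau–Demjanov-type ring enlargement. Ring B is not closed by a cyclisation but arises by one-carbon enlargement of the seven-membered ring, the new C3 being inserted between C2 and C4 (bonds C2–C3 and C3–C4). No stereocentre of the product is created: C3 carries silicon only transiently, C5 and C9 are untouched, and C22 stays in its thermodynamically preferred trans-fused configuration. The step needs migration of the C4 methylene in preference to the C22 ring-fusion methine; in the betaine the bulky Me3Si group is expected to avoid the substituted C22 side, which leaves C4 antiperiplanar to the departing N2, the usual preference of silyldiazomethane homologations for the less substituted α-carbon. The silyl group of 29 should also block a second insertion, and the silyl ether and the tetrasubstituted alkene are expected to be inert to AlMe3 at low temperature.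

Step 18
Reactants: 30 5-8-6-5 tetracyclic C2 ketone tert-butyldimethylsilyl ether
Product: 32 C2 enol triflate (C2=C3) of 30, via lithium enolate 31 (not isolated)
Conditions: LiN(SiMe3)2, THF, −78 °C; then PhNTf2, −78 → 0 °C
Reagents that add atoms: N-phenylbis(trifluoromethanesulfonimide), O=S(=O)(N(c1ccccc1)S(=O)(=O)C(F)(F)F)C(F)(F)F
Why: Kinetic enolisation with the hindered amide base removes a proton from the new C3 methylene and not from the C22 ring-fusion methine, and O-sulfonylation traps the enolate as the ring-cis enol triflate without epimerising C22.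

Step 19
Reactants: 32 C2 enol triflate
Product: 33 tert-butyldimethylsilyl ether of the target
Conditions: Me2CuLi (from CuI, MeLi), THF, −20 → 0 °C
Reagents that add atoms: lithium dimethylcuprate, [Li+].C[Cu-]C
Why: Cuprate coupling of the enol triflate (oxidative addition and reductive elimination at copper) replaces OTf by the C1 methyl with retention of the position and geometry of the C2=C3 alkene.

Step 20
Reactants: 33 tert-butyldimethylsilyl ether of the target
Product: 34 target dienol (5S,9S,11S,12S,17R,19R,22S,25S)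
Conditions: Bu4NF, THF, rt → 45 °C
Reagents that add atoms: none
Why: Fluoride-mediated cleavage of the silyl ether, driven by Si–F bond formation, frees the C17 alcohol without affecting the two alkenes or any stereocentre.

**Compound list**

1 | 2-methylcyclopent-2-en-1-one | CC1=CCCC1=O | starting material
2 | chloromagnesium (3S)-3-{[dimethyl(phenyl)silyl]methyl}-2-methylcyclopent-1-en-1-olate | C[Si](C)(c1ccccc1)C[C@H]1CCC(O[Mg]Cl)=C1C | intermediate
3 | (2R,3S)-3-{[dimethyl(phenyl)silyl]methyl}-2-methyl-2-(prop-2-en-1-yl)cyclopentan-1-one | C[Si](C)(c1ccccc1)C[C@H]1CCC(=O)[C@]1(C)CC=C | intermediate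
4 | trimethylsilyl enol ether of 3, {[(4S,5R)-4-{[dimethyl(phenyl)silyl]methyl}-5-methyl-5-(prop-2-en-1-yl)cyclopent-1-en-1-yl]oxy}trimethylsilane | C[Si](C)(c1ccccc1)C[C@H]1CC=C(O[Si](C)(C)C)[C@]1(C)CC=C | intermediate
5 | (4S,5R)-4-{[dimethyl(phenyl)silyl]methyl}-5-methyl-5-(prop-2-en-1-yl)cyclopent-2-en-1-one | C[Si](C)(c1ccccc1)C[C@H]1C=CC(=O)[C@]1(C)CC=C | intermediate
6 | trimethylsilyl enol ether of 7 (C17–OSiMe3, C16=C17, ring stereocentres as in 7) | C[Si](C)(c1ccccc1)C[C@H]1[C@H](C(C)C)C=C(O[Si](C)(C)C)[C@]1(C)CC=C | intermediate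
7 | (2R,3S,4S)-3-{[dimethyl(phenyl)silyl]methyl}-2-methyl-4-(propan-2-yl)-2-(prop-2-en-1-yl)cyclopentan-1-one | C[Si](C)(c1ccccc1)C[C@H]1[C@H](C(C)C)CC(=O)[C@]1(C)CC=C | intermediate
8 | (1R,2R,3S,4S)-3-{[dimethyl(phenyl)silyl]methyl}-2-methyl-4-(propan-2-yl)-2-(prop-2-en-1-yl)cyclopentan-1-ol | C[Si](C)(c1ccccc1)C[C@H]1[C@H](C(C)C)C[C@@H](O)[C@]1(C)CC=C | intermediate
9 | tert-butyl{[(1R,2R,3S,4S)-3-{[dimethyl(phenyl)silyl]methyl}-2-methyl-4-(propan-2-yl)-2-(prop-2-en-1-yl)cyclopentyl]oxy}dimethylsilane | C[Si](C)(c1ccccc1)C[C@H]1[C@H](C(C)C)C[C@@H](O[Si](C)(C)C(C)(C)C)[C@]1(C)CC=C | intermediate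
10 | B-alkyl-9-borabicyclo[3.3.1]nonane adduct of 9 (boron on the terminal carbon of the former allyl group) | C[Si](C)(c1ccccc1)C[C@H]1[C@H](C(C)C)C[C@@H](O[Si](C)(C)C(C)(C)C)[C@]1(C)CCCB1C2CCCC1CCC2 | intermediate
11 | 3-[(1R,2S,3S,5R)-5-{[tert-butyl(dimethyl)silyl]oxy}-2-{[dimethyl(phenyl)silyl]methyl}-1-methyl-3-(propan-2-yl)cyclopentyl]propan-1-ol | C[Si](C)(c1ccccc1)C[C@H]1[C@H](C(C)C)C[C@@H](O[Si](C)(C)C(C)(C)C)[C@]1(C)CCCO | intermediate
12 | 3-[(1R,2S,3S,5R)-5-{[tert-butyl(dimethyl)silyl]oxy}-2-{[dimethyl(phenyl)silyl]methyl}-1-methyl-3-(propan-2-yl)cyclopentyl]propanoic acid | C[Si](C)(c1ccccc1)C[C@H]1[C@H](C(C)C)C[C@@H](O[Si](C)(C)C(C)(C)C)[C@]1(C)CCC(=O)O | intermediate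
13 | 3-[(1R,2S,3S,5R)-5-{[tert-butyl(dimethyl)silyl]oxy}-2-{[dimethyl(phenyl)silyl]methyl}-1-methyl-3-(propan-2-yl)cyclopentyl]-N-methoxy-N-methylpropanamide | C[Si](C)(c1ccccc1)C[C@H]1[C@H](C(C)C)C[C@@H](O[Si](C)(C)C(C)(C)C)[C@]1(C)CCC(=O)N(C)OC | intermediate
14 | 3-[(1R,2S,3S,5R)-5-{[tert-butyl(dimethyl)silyl]oxy}-2-(hydroxymethyl)-1-methyl-3-(propan-2-yl)cyclopentyl]-N-methoxy-N-methylpropanamide | OC[C@H]1[C@H](C(C)C)C[C@@H](O[Si](C)(C)C(C)(C)C)[C@]1(C)CCC(=O)N(C)OC | intermediate
15 | 3-[(1R,2S,3S,5R)-5-{[tert-butyl(dimethyl)silyl]oxy}-2-(iodomethyl)-1-methyl-3-(propan-2-yl)cyclopentyl]-N-methoxy-N-methylpropanamide | IC[C@H]1[C@H](C(C)C)C[C@@H](O[Si](C)(C)C(C)(C)C)[C@]1(C)CCC(=O)N(C)OC | intermediate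
16 | 3-methylcyclopent-2-en-1-one | CC1=CC(=O)CC1 | starting material
17 | bis{[(3S)-3-methylcyclopent-1-en-1-yl]oxy}diphenylsilane | C[C@@H]1C=C(O[Si](c2ccccc2)(c2ccccc2)OC2=C[C@@H](C)CC2)CC1 | intermediate
18 | lithium (3S)-3-methylcyclopent-1-en-1-olate | [Li]OC1=C[C@@H](C)CC1 | intermediate
19 | (3S)-3-methylcyclopent-1-en-1-yl trifluoromethanesulfonate | O=S(=O)(OC1=C[C@@H](C)CC1)C(F)(F)F | intermediate
20 | (3S)-1-ethynyl-3-methylcyclopent-1-ene | C#CC1=C[C@@H](C)CC1 | intermediate
21 | dimethyl{(1E)-2-[(3S)-3-methylcyclopent-1-en-1-yl]prop-1-en-1-yl}alane | C/C(=C\[Al](C)C)C1=C[C@@H](C)CC1 | intermediate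
22 | (3S)-1-[(1E)-1-iodoprop-1-en-2-yl]-3-methylcyclopent-1-ene | C/C(=C\I)C1=C[C@@H](C)CC1 | intermediate
23 | alkylzinc iodide from 15 (C10–ZnI) | I[Zn]C[C@H]1[C@H](C(C)C)C[C@@H](O[Si](C)(C)C(C)(C)C)[C@]1(C)CCC(=O)N(C)OC | intermediate
24 | 3-[(1R,2S,3S,5R)-5-{[tert-butyl(dimethyl)silyl]oxy}-1-methyl-2-{(2E)-3-[(3S)-3-methylcyclopent-1-en-1-yl]but-2-en-1-yl}-3-(propan-2-yl)cyclopentyl]-N-methoxy-N-methylpropanamide | C/C(=C\C[C@H]1[C@H](C(C)C)C[C@@H](O[Si](C)(C)C(C)(C)C)[C@]1(C)CCC(=O)N(C)OC)C1=C[C@@H](C)CC1 | intermediate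
25 | 1-chloro-4-[(1R,2S,3S,5R)-5-{[tert-butyl(dimethyl)silyl]oxy}-1-methyl-2-{(2E)-3-[(3S)-3-methylcyclopent-1-en-1-yl]but-2-en-1-yl}-3-(propan-2-yl)cyclopentyl]butan-2-one | C/C(=C\C[C@H]1[C@H](C(C)C)C[C@@H](O[Si](C)(C)C(C)(C)C)[C@]1(C)CCC(=O)CCl)C1=C[C@@H](C)CC1 | intermediate
26 | oxyallyl cation (zwitterion C22=C2(O−)–C4H2+) from 25 | C/C(=C\C[C@H]1[C@H](C(C)C)C[C@@H](O[Si](C)(C)C(C)(C)C)[C@]1(C)CC=C([O-])[CH2+])C1=C[C@@H](C)CC1 | intermediate
27 | (5S,9S,11S,12S,17R,19R,22S,25S) 5-7-6-5 tetracyclic C2 ketone tert-butyldimethylsilyl ether (no C3, no C1 methyl, C6=C7) | O=C1C[C@@H]2/C(=C(/C)[C@H]3C[C@H]4[C@H](C(C)C)C[C@@H](O[Si](C)(C)C(C)(C)C)[C@]4(C)C[C@H]13)CC[C@@H]2C | intermediate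
28 | (trimethylsilyl)diazomethane | C[Si](C)(C)C=[N+]=[N-] | starting material
29 | 3-(trimethylsilyl) derivative of 30 (α-silyl ketone, C3 configuration not defined) | O=C1C([Si](C)(C)C)C[C@@H]2/C(=C(/C)[C@H]3C[C@H]4[C@H](C(C)C)C[C@@H](O[Si](C)(C)C(C)(C)C)[C@]4(C)C[C@H]13)CC[C@@H]2C | intermediate
30 | (5S,9S,11S,12S,17R,19R,22S,25S) 5-8-6-5 tetracyclic C2 ketone tert-butyldimethylsilyl ether | O=C1CC[C@@H]2/C(=C(/C)[C@H]3C[C@H]4[C@H](C(C)C)C[C@@H](O[Si](C)(C)C(C)(C)C)[C@]4(C)C[C@H]13)CC[C@@H]2C | intermediate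
31 | lithium enolate of 30 (C2–OLi, C2=C3) | [Li]O/C1=C/C[C@@H]2/C(=C(/C)[C@H]3C[C@H]4[C@H](C(C)C)C[C@@H](O[Si](C)(C)C(C)(C)C)[C@]4(C)C[C@H]13)CC[C@@H]2C | intermediate
32 | C2 enol triflate of 30 (C2=C3, ring-cis) | O=S(=O)(O/C1=C/C[C@@H]2/C(=C(/C)[C@H]3C[C@H]4[C@H](C(C)C)C[C@@H](O[Si](C)(C)C(C)(C)C)[C@]4(C)C[C@H]13)CC[C@@H]2C)C(F)(F)F | intermediate
33 | tert-butyldimethylsilyl ether of the target | C/C1=C/C[C@@H]2/C(=C(/C)[C@H]3C[C@H]4[C@H](C(C)C)C[C@@H](O[Si](C)(C)C(C)(C)C)[C@]4(C)C[C@H]13)CC[C@@H]2C | intermediate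
34 | target, (5S,9S,11S,12S,17R,19R,22S,25S) 5-8-6-5 tetracyclic dienol (C2=C3, C6=C7) | C/C1=C/C[C@@H]2/C(=C(/C)[C@H]3C[C@H]4[C@H](C(C)C)C[C@@H](O)[C@]4(C)C[C@H]13)CC[C@@H]2C | target

**Totals and risks**

Total step count: 20. Longest linear sequence: 17 (steps 1–10 and 14–20).

The three steps most likely to fail:

1. Step 16. Ionisation of the primary chloride may be slow, so that capture of the weakly stabilised oxyallyl cation by the solvent or Favorskii rearrangement competes with cycloaddition; bonding on the diene face syn to the C25 methyl may also lower face selectivity. Fallback, from amide 24 back to ketone 27: dichloromethyllithium (CH2Cl2, LDA, THF, −78 °C) acylates 24 to the dichloromethyl ketone F1. Et3N in CF3CH2OH ionises F1 to a chlorine-stabilised oxyallyl cation, whose intramolecular (4+3) cycloaddition gives the 4-chloro ketone F2. Zn–Cu couple with NH4Cl in MeOH then removes the chlorine reductively to give 27.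

2. Step 17. Migration of the C22 methine may compete with that of C4, or the betaine may close to an epoxide. Fallback, from ketone 27 back to ketone 30, with the regiochemistry fixed by enolisation: LDA and Me3SiCl give the less substituted trimethylsilyl enol ether F3 (C2=C4). Simmons–Smith cyclopropanation (Et2Zn, CH2I2) gives the siloxycyclopropane F4. FeCl3 in DMF cleaves the internal cyclopropane bond oxidatively to the ring-enlarged β-chloro ketone F5. NaOAc in MeOH eliminates HCl to the cyclooctenone F6, and conjugate reduction with [CuH(PPh3)]6 gives 30.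

3. Step 1. Enantiofacial discrimination in the copper-catalysed addition of the α-silyl organomagnesium reagent may be insufficient. Fallback, from enone 1 back to ketone 3: the same three-component coupling under achiral CuI catalysis gives 3 as the racemate, that is together with its enantiomer F7, and preparative chromatography on a chiral stationary phase separates the two.

**Further compounds**

F1 | step 16 | dichloromethyl ketone analogue of 25 (C4 bears two chlorines) | C/C(=C\C[C@H]1[C@H](C(C)C)C[C@@H](O[Si](C)(C)C(C)(C)C)[C@]1(C)CCC(=O)C(Cl)Cl)C1=C[C@@H](C)CC1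
F2 | step 16 | 4-chloro derivative of 27 (C4 configuration not defined) | O=C1C(Cl)[C@@H]2/C(=C(/C)[C@H]3C[C@H]4[C@H](C(C)C)C[C@@H](O[Si](C)(C)C(C)(C)C)[C@]4(C)C[C@H]13)CC[C@@H]2C
F3 | step 17 | trimethylsilyl enol ether of 27 (C2–OSiMe3, C2=C4) | C[Si](C)(C)OC1=C[C@@H]2/C(=C(/C)[C@H]3C[C@H]4[C@H](C(C)C)C[C@@H](O[Si](C)(C)C(C)(C)C)[C@]4(C)C[C@H]13)CC[C@@H]2C
F4 | step 17 | siloxycyclopropane from F3 (cyclopropane C2–C3–C4) | C[Si](C)(C)OC15CC5[C@@H]2/C(=C(/C)[C@H]3C[C@H]4[C@H](C(C)C)C[C@@H](O[Si](C)(C)C(C)(C)C)[C@]4(C)C[C@H]13)CC[C@@H]2C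
F5 | step 17 | 4-chloro derivative of 30 (β-chloro ketone, C4 configuration not defined) | O=C1CC(Cl)[C@@H]2/C(=C(/C)[C@H]3C[C@H]4[C@H](C(C)C)C[C@@H](O[Si](C)(C)C(C)(C)C)[C@]4(C)C[C@H]13)CC[C@@H]2C
F6 | step 17 | 3,4-didehydro derivative of 30 (cyclooct-2-enone, C3=C4 cis) | O=C1/C=C\[C@@H]2/C(=C(/C)[C@H]3C[C@H]4[C@H](C(C)C)C[C@@H](O[Si](C)(C)C(C)(C)C)[C@]4(C)C[C@H]13)CC[C@@H]2C
F7 | step 1 | (2S,3R)-3-{[dimethyl(phenyl)silyl]methyl}-2-methyl-2-(prop-2-en-1-yl)cyclopentan-1-one (enantiomer of 3) | C[Si](C)(c1ccccc1)C[C@@H]1CCC(=O)[C@@]1(C)CC=C
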